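The data were generated by integration from invented constants; scatter was added.

- The easy step comes first. With the main step by itself, dissolved substrate + reagent → target, and c_reagent held at its charge, the rate is pseudo-first-order in dissolved substrate and integrates in closed form: c_target = k · c_reagent · ∫c_dissolved substrate dt.
- So c_target at the end, divided by the reagent charged, equals k∫c_dissolved substrate dt. The solid charge does not enter this ratio, provided solid remains and c_dissolved substrate follows the same course.

all flasks: solid substrate 0.14 M
- east: reagent 0.28 M; run made earlier
- west: reagent 0.63 M; run made earlier
- flask: reagent 0.420 M; time 10 d

| run | time / d | target / % | solid product / % |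
|---|---|---|---|
| east | 0.833 | 0.6 | 0 |
| east | 1.25 | 2.7 | 0.9 |
| east | 1.67 | 3.5 | 0 |
| east | 3.00 | 7.6 | 0.5 |
| east | 4.00 | 10.6 | 0 |
| east | 6.00 | 18.8 | 0 |
| east | 10.0 | 31.0 | 0 |
| west | 0.833 | 2.1 | 0.7 |
| west | 1.25 | 4.3 | 0 |
| west | 1.67 | 6.8 | 0 |
| west | 3.00 | 11.1 | 0 |
| west | 4.00 | 20.3 | 0 |
| west | 6.00 | 27.1 | 0 |
| west | 10.0 | 54.8 | 17.6 |

(standard deviation of a reading: 1 percentage point)

- percentages count the solid substrate that a species holds: one side product counts as two
- target is meant together with its solid product
- solid, in amounts per volume of the solution: solid substrate, solid product
- reactions considered so far: solid substrate <-> dissolved substrate; dissolved substrate + reagent -> target; 2 dissolved substrate -> side product; solid product <-> target; target <-> isomer of the product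
- at the start none of the solid substrate is in solution
- dissolved substrate means what is dissolved; the solid is not counted in it

- the target and solid product together standing at 10 d, as a percentage of the solid substrate charged
- concentration of dissolved substrate in solution at 10 d, in percent of saturation

- At 10 d the east run reads a ratio of 0.155, and I hold c_reagent at its charge as an approximation. With the main step by itself, I give the flask this ratio and reckon it at 46.5 %.
- Now I add the dissolving balance. The west run reads 0.122, less than east, and I take this to mean that more reagent draws c_dissolved substrate lower.
- Interpolating linearly in the reagent charge, I reckon the target-per-reagent ratio at 10 d for the flask as 0.142, which lowers my flask figure to 42.5 %.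
- I add no separate correction for the rest. Whatever side product and isomer of the product take in the east and west runs already sits inside the two ratios, and crystals barely move the sum of target and solid product. The ratio holds k and the integral as one product, so I give no saturation of my own.
- The forecast gives 46 % and 70 %, holding that “the solution stays fairly near saturation”.
- The flask gives 41.3 % and 33.2 %. At 4.75 d in the flask, dissolved substrate is made 1.02 times as fast as it is used up. The flask's ratio is 0.138 against my 0.142, a gap of 1.2 percentage points in the yield.

    solid substrate ⇌ dissolved substrate, rate k1*(cs1 - [dissolved substrate]) while solid is left; crystals form when [dissolved substrate] > cs1 (solubility = 0.0510 M, k = 0.0140 /h)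
    dissolved substrate + reagent → target (k = 0.0620 /M/h)
    2 dissolved substrate → side product (k = 0.200 /M/h)
    solid product ⇌ target, rate k4*(cs4 - [target]) while solid is left; crystals form when [target] > cs4 (solubility = 49.0 mM, k = 0.240 /h)
    target ⇌ isomer of the product (K = 0.500, k = 0.0580 /h)

- A neighbour flask has the same reagent charge and time but 0.24 M of solid substrate, so my ratio 0.142 gives 24.8 %. The computed neighbour flask gives 24.1 %, with 49.3 % still standing as solid substrate.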